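**Strategy**

Everything rests on cutting ring A at C3–C4. The key step exploits two features: ring A is an α-acyloxy ketone (C2 ketone, C3 angelate), so C3 is an enol carbon, and C4 carries two methyls on C5 of ring B, so it is a tertiary-cation site that (S)-carvone supplies as its isopropenyl group together with ring B (C5–C10, C7=C8, C8 methyl). In one operation C3 attacks the C4 cation, which closes ring A, makes quaternary C4 beside the C3 ester stereocentre and frees the C2 ketone. The precursor is a ring B cyclohexene bearing a 2-chloropropan-2-yl group on C5, a Z acyloxy enol silane arm on quaternary C10 and the coumarin ether on C11.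

Key step: step 10

Remark: carbons are numbered throughout as in the target decalin (ring A: C1–C5 and C10; ring B: C5–C10; C11 is the oxymethylene carbon on C9), also in the monocyclic intermediates; LiN(i-Pr)2 and KN(SiMe3)2 are used as purchased solutions.

**Route**

Step 1
Reactants: 1 (S)-(+)-carvone; 2 iodomethane
Product: 4 trans-6-methylcarvone (methyl on the α′ carbon C10 trans to the isopropenyl group on C5), via lithium dienolate of carvone 3 (not isolated)
Conditions: LiN(i-Pr)2, THF, −78 °C; then 2, −78 → −20 °C
Reagents that add atoms: none
Why: Kinetic deprotonation of the enone at the α′ methylene and methylation of the cross-conjugated lithium dienolate (enolate alkylation) should occur anti to the isopropenyl group and give mainly the trans methyl compound, although the configuration of this carbon is erased again in step 2.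

Step 2
Reactants: 4 trans-6-methylcarvone; 5 3-bromo-1-(trimethylsilyl)prop-1-yne
Product: 7 6-methyl-6-[3-(trimethylsilyl)prop-2-yn-1-yl]carvone (quaternary C10 with the methyl cis and the C1–C3 arm trans to the isopropenyl group on C5), via lithium enolate of 6-methylcarvone 6 (not isolated)
Conditions: LiN(i-Pr)2, THF, −78 °C; then 5, DMPU, −78 → −10 °C
Reagents that add atoms: none
Why: A second kinetic enolisation at the same α′ carbon followed by enolate alkylation with the reactive propargylic bromide should bring the C1–C3 arm in anti to the isopropenyl group on C5, which fixes quaternary C10 with its methyl cis and the arm trans to that group.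

Step 3
Reactants: 7 6-methyl-6-(silylpropargyl)carvone
Product: 8 tertiary chloride (7 with a 2-chloropropan-2-yl group on C5 in place of isopropenyl; enone and silyl alkyne unchanged)
Conditions: HCl (g), CH2Cl2, −40 °C
Reagents that add atoms: hydrogen chloride, Cl
Why: Markovnikov hydrochlorination of the electron-rich 1,1-disubstituted alkene is expected to be selective because the conjugated C7=C8 bond and the silyl alkyne are far less basic, and the cold chloride-rich medium should collapse the C4 cation to the tertiary chloride before it can engage the alkyne; no stereocentre is formed.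

Step 4
Reactants: 8 tertiary chloride enone; 9 trimethylsulfonium iodide
Product: 12 C9 spiro vinyl oxirane (C9–O–C11 ring with the oxygen cis and C11 trans to the C10 methyl; C7=C8 retained), via dimethylsulfonium methylide 10 (not isolated), via sulfonium alkoxide betaine 11 (not isolated)
Conditions: 9, KN(SiMe3)2, THF, −20 °C; then 8, −20 → 0 °C
Reagents that add atoms: none
Why: Corey–Chaykovsky epoxidation, in which the small sulfonium ylide should add 1,2 and irreversibly to the C9 carbonyl along the axial trajectory on the face away from the axial C10 methyl, so that C11 enters anti and the oxirane oxygen lies syn to that methyl, while the chloride has no enolate partner because C10 is quaternary.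

Step 5
Reactants: 12 C9 spiro vinyl oxirane
Product: 13 homoallylic alcohol (C9–H; hydroxymethyl C11 cis to the C10 methyl; C7=C8 in place)
Conditions: Pd2(dba)3·CHCl3 (cat.), PBu3, HCO2H, NEt3, dioxane, rt → 40 °C
Reagents that add atoms: none
Why: Palladium-catalysed formate hydrogenolysis of an alkenyl oxirane, in which zerovalent palladium should ionise the allylic C9–O bond from the face opposite oxygen and, after formate exchange and loss of CO2, pass hydride to the more substituted allyl terminus C9 on that same face, so that C9–H forms with inversion, C11 ends up cis to the C10 methyl and the C7=C8 bond stays in place.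

Step 6
Reactants: 13 homoallylic alcohol; 14 umbelliferone (7-hydroxycoumarin)
Product: 15 umbelliferyl ether (C11–O–C7 of the coumarin; silyl alkyne and tertiary chloride retained)
Conditions: PPh3, DIAD, THF, 0 °C → rt
Reagents that add atoms: none
Why: Mitsunobu etherification, in which the acidic phenol of umbelliferone should displace the oxyphosphonium derivative of the primary C11 alcohol under neutral conditions that spare the tertiary chloride, with no stereocentre touched.

Step 7
Reactants: 15 umbelliferyl ether
Product: 16 terminal alkyne (15 without the trimethylsilyl group)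
Conditions: K2CO3 (cat.), MeOH/THF, 0 °C
Reagents that add atoms: none
Why: Base-catalysed protodesilylation of the alkynylsilane by methanol is fast at 0 °C, where methanolysis of the tertiary chloride and opening of the coumarin lactone should not compete.

Step 8
Reactants: 16 terminal alkyne; 17 angelic acid
Product: 18 α-angeloyloxy methyl ketone (C2 ketone; C3 a CH2 carrying the angelate)
Conditions: [(1-Ad)2P(2-morpholinophenyl)]AuNTf2 (5 mol%), 8-methylquinoline N-oxide, PhCl, rt
Reagents that add atoms: 8-methylquinoline N-oxide, Cc1cccc2ccc[n+]([O-])c12
Why: Gold-catalysed alkyne oxidation with O–H insertion, in which the N-oxide should deliver oxygen to the internal carbon C2 of the gold-activated terminal alkyne and the α-oxo gold carbene so formed at C3 is captured by angelic acid, the P,N ligand tempering the carbene so that capture outruns a second oxidation, while the equatorial C10 arm cannot reach the C7=C8 face without an unfavourable ring flip.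

Step 9
Reactants: 18 α-angeloyloxy methyl ketone
Product: 19 (Z)-acyloxy enol silane (C2–OTBS, C2=C3, angelate oxygen on C3 cis to the silyloxy group and trans to C1)
Conditions: TBSOTf, NEt3, CH2Cl2, −78 → 0 °C
Reagents that add atoms: tert-butyldimethylsilyl trifluoromethanesulfonate, CC(C)(C)[Si](C)(C)OS(=O)(=O)C(F)(F)F
Why: Soft enolisation with a silyl triflate and an amine should go toward C3, whose hydrogens are acidified by the ester oxygen and unhindered, in preference to the neopentyl C1, and should give the Z enol silane with the acyloxy group trans to C1, which avoids allylic strain with the C10 substituents.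

Step 10
Reactants: 19 (Z)-acyloxy enol silane
Product: 20 target CNP0111364.1 (3S,5S,9R,10R in the decalin numbering used here)
Conditions: TiCl4 (2.5 equiv), 2,6-di-tert-butyl-4-methylpyridine (0.3 equiv), CH2Cl2, −78 °C; aq. NaHCO3
Reagents that add atoms: none
Why: Proposed new method: TiCl4 should abstract chloride from C4 to give the tertiary cation as an ion pair, C3 of the enol silane attacks it, and the resulting C2 silyloxycarbenium ion hands its silyl group to chloride, which releases the ketone and tert-butyldimethylsilyl chloride; the closest known reaction type is the Lewis-acid α-tert-alkylation of ketone silyl enol ethers with tertiary alkyl chlorides, extended here to an intramolecular case with a 1-acyloxy-2-silyloxy alkene, a nucleophile class established in Mukaiyama aldol additions. Ring A closes in a 6-(enolendo)-exo-tet mode through a chair in which the C5 and C10 arms are both equatorial on ring B, so the trans ring fusion preset by C5 and C10 is retained. C3 is the only new stereocentre and is controlled by the Z geometry of the enol silane: the acyloxy group is anti to C1 across C2=C3 and therefore becomes equatorial in the chair, cis to the C10 methyl, while the C3 hydrogen becomes axial. The selectivity needed is C-alkylation at C3 over O-alkylation, over proton loss from the cation and over any reaction at C7=C8; carbon is the kinetically preferred terminus of an enol silane, the two reacting carbons are held in a 1,6 relationship across quaternary C10, and the cation is formed without protic acid while the hindered pyridine traps stray HCl. The main uncertainty is the lower nucleophilicity of an enol carbon that carries an acyloxy group, which the intramolecular, strain-free closure is expected to offset. C4 becomes quaternary without being a stereocentre, and C3 stays epimerisable through the C2 enol if correction toward the equatorial ester were needed.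

**Compound list**

1 | (S)-(+)-carvone, (5S)-2-methyl-5-(prop-1-en-2-yl)cyclohex-2-en-1-one | CC1=CC[C@@H](CC1=O)C(C)=C | starting material
2 | iodomethane | CI | starting material
3 | lithium dienolate of carvone (O–Li on the former carbonyl carbon, new C=C toward the α′ carbon) | CC1=CC[C@@H](C=C1[O-])C(C)=C.[Li+] | intermediate
4 | trans-6-methylcarvone (α′ methyl trans to isopropenyl) | C[C@H]1C(=O)C(C)=CC[C@@H]1C(C)=C | intermediate
5 | 3-bromo-1-(trimethylsilyl)prop-1-yne | C[Si](C)(C)C#CCBr | starting material
6 | lithium enolate of 6-methylcarvone (tetrasubstituted C9=C10 enolate) | CC1=CC[C@@H](C(C)=C1[O-])C(C)=C.[Li+] | intermediate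
7 | 6-methyl-6-[3-(trimethylsilyl)prop-2-yn-1-yl]carvone (C10 methyl cis, propargyl arm trans to isopropenyl) | C[Si](C)(C)C#CC[C@@]1(C)C(=O)C(C)=CC[C@@H]1C(C)=C | intermediate
8 | tertiary chloride: 7 with 2-chloropropan-2-yl on C5 | C[Si](C)(C)C#CC[C@@]1(C)C(=O)C(C)=CC[C@@H]1C(C)(C)Cl | intermediate
9 | trimethylsulfonium iodide | C[S+](C)C.[I-] | starting material
10 | dimethylsulfonium methylide | C[S+](C)[CH2-] | intermediate
11 | sulfonium alkoxide betaine (C9 alkoxide, C11 bearing dimethylsulfonium, C11 trans to the C10 methyl) | C[Si](C)(C)C#CC[C@@]1(C)[C@@]([O-])(C[S+](C)C)C(C)=CC[C@@H]1C(C)(C)Cl | intermediate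
12 | C9 spiro vinyl oxirane (oxygen cis, C11 trans to the C10 methyl) | C[Si](C)(C)C#CC[C@@]1(C)[C@@]2(CO2)C(C)=CC[C@@H]1C(C)(C)Cl | intermediate
13 | homoallylic alcohol (C9–H, CH2OH cis to the C10 methyl, C7=C8) | C[Si](C)(C)C#CC[C@@]1(C)[C@H](CO)C(C)=CC[C@@H]1C(C)(C)Cl | intermediate
14 | umbelliferone (7-hydroxycoumarin) | Oc1ccc2ccc(=O)oc2c1 | starting material
15 | umbelliferyl ether of 13 | C[Si](C)(C)C#CC[C@@]1(C)[C@H](COc2ccc3ccc(=O)oc3c2)C(C)=CC[C@@H]1C(C)(C)Cl | intermediate
16 | terminal alkyne (desilylated 15) | C#CC[C@@]1(C)[C@H](COc2ccc3ccc(=O)oc3c2)C(C)=CC[C@@H]1C(C)(C)Cl | intermediate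
17 | angelic acid, (Z)-2-methylbut-2-enoic acid | C/C=C(/C)C(=O)O | starting material
18 | α-angeloyloxy methyl ketone (C2 ketone, C3 angelate) | C/C=C(/C)C(=O)OCC(=O)C[C@@]1(C)[C@H](COc2ccc3ccc(=O)oc3c2)C(C)=CC[C@@H]1C(C)(C)Cl | intermediate
19 | (Z)-1-angeloyloxy-2-(tert-butyldimethylsilyloxy) alkene with tertiary chloride | C/C=C(/C)C(=O)O/C=C(\O[Si](C)(C)C(C)(C)C)C[C@@]1(C)[C@H](COc2ccc3ccc(=O)oc3c2)C(C)=CC[C@@H]1C(C)(C)Cl | intermediate
20 | CNP0111364.1: trans-fused decalin with C2 ketone, equatorial C3 angelate, C4 gem-dimethyl, C7=C8 with C8 methyl, C9 CH2–O–(7-coumarinyl) and C10 methyl; C3 ester, C11 and C10 methyl on one face, H5 and H9 on the other (3S,5S,9R,10R) | C/C=C(/C)C(=O)O[C@@H]1C(=O)C[C@@]2(C)[C@H](COc3ccc4ccc(=O)oc4c3)C(C)=CC[C@@H]2C1(C)C | target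

**Step count**

Total step count: 10. Longest linear sequence: 10 steps (1 to 20).

**Steps most likely to fail**

1. Step 10. The C4 cation may lose a proton or recapture chloride faster than the acyloxy-deactivated enol carbon attacks it, or the closure may run with poor facial control at C3. The fallback closes ring A with a plain enol silane and brings the ester in afterwards, all by known reaction types. It sets out from alkyne 16, which is hydrated (Ph3PAuNTf2, wet dioxane) to the methyl ketone F1. Kinetic enolisation at the methyl group (LiN(i-Pr)2, Me3SiCl, THF, −78 °C) gives the terminal trimethylsilyl enol ether F2, and TiCl4 in CH2Cl2 at −78 °C closes ring A by the established α-tert-alkylation to the C3-unsubstituted 2-ketone F3. Enolisation of this trans-fused 2-ketone should go toward C3, so trifluoroacetylation (LiN(SiMe3)2, CF3CO2CH2CF3, THF, −78 °C) gives the 3-trifluoroacetyl ketone F4, and detrifluoroacetylative diazo transfer (MsN3, NEt3, MeCN) gives the 3-diazo-2-ketone F5. Rh2(OAc)4-catalysed O–H insertion of F5 into angelic acid 17 returns to the route at target 20; protonation of the intermediate enol on the face away from the C10 and axial C4 methyls should place the ester equatorial.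

2. Step 5. Ionisation of the oxirane may be slow because the C9–O bond lies close to the plane of the alkene, and the hydride may be delivered to C7 or lost through diene formation. The fallback avoids the oxirane altogether. It sets out from chloro enone 8, which is methylenated with Cp2TiMe2 (toluene, 65 °C) to the 7,9(11)-diene F6. 9-BBN should add to the terminal methylene from the face away from the axial C10 methyl to give the C11 borane F7, and oxidation with NaBO3·4H2O returns to the route at alcohol 13.

3. Step 8. The oxo-carbene may be diverted by a second oxidation or by attack on C7=C8 before angelic acid captures it. The fallback brings the ester in by substitution and involves no carbene. It sets out from alkyne 16, which is brominated at the alkyne terminus (NBS, DBU, MeCN) to the 1-bromoalkyne F8. Gold-catalysed hydration (Ph3PAuNTf2, wet 1,2-dichloroethane) gives the bromomethyl ketone F9, and displacement of bromide with angelic acid 17 and Cs2CO3 in DMF at rt returns to the route at keto ester 18.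

**Further compounds**

F1 | step 10 | methyl ketone (C2 ketone, C3 methyl) | CC(=O)C[C@@]1(C)[C@H](COc2ccc3ccc(=O)oc3c2)C(C)=CC[C@@H]1C(C)(C)Cl
F2 | step 10 | terminal trimethylsilyl enol ether (C2–OSiMe3, C2=C3H2) | C=C(O[Si](C)(C)C)C[C@@]1(C)[C@H](COc2ccc3ccc(=O)oc3c2)C(C)=CC[C@@H]1C(C)(C)Cl
F3 | step 10 | C3-unsubstituted 2-ketone (target skeleton without the angelate) | C1C(=O)C[C@@]2(C)[C@H](COc3ccc4ccc(=O)oc4c3)C(C)=CC[C@@H]2C1(C)C
F4 | step 10 | 3-trifluoroacetyl ketone (enolised, C3 not defined) | FC(F)(F)C(=O)C1C(=O)C[C@@]2(C)[C@H](COc3ccc4ccc(=O)oc4c3)C(C)=CC[C@@H]2C1(C)C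
F5 | step 10 | 3-diazo-2-ketone | [N-]=[N+]=C1C(=O)C[C@@]2(C)[C@H](COc3ccc4ccc(=O)oc4c3)C(C)=CC[C@@H]2C1(C)C
F6 | step 5 | 7,9(11)-diene (C9 exocyclic methylene) | C[Si](C)(C)C#CC[C@@]1(C)C(=C)C(C)=CC[C@@H]1C(C)(C)Cl
F7 | step 5 | C11 borane (B-alkyl-9-borabicyclo[3.3.1]nonane, C11 cis to the C10 methyl) | C[Si](C)(C)C#CC[C@@]1(C)[C@H](CB2C3CCCC2CCC3)C(C)=CC[C@@H]1C(C)(C)Cl
F8 | step 8 | 1-bromoalkyne | BrC#CC[C@@]1(C)[C@H](COc2ccc3ccc(=O)oc3c2)C(C)=CC[C@@H]1C(C)(C)Cl
F9 | step 8 | bromomethyl ketone (C2 ketone, C3 CH2Br) | BrCC(=O)C[C@@]1(C)[C@H](COc2ccc3ccc(=O)oc3c2)C(C)=CC[C@@H]1C(C)(C)Cl
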